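## Analysis of the target

The target is a 3-deoxy biflavonoid. A luteoliflavan unit (phloroglucinol ring A, pyran ring C, catechol ring B) is bonded through its C4 to C8 of (−)-epigallocatechin 3-O-gallate (ring D, pyran ring F, pyrogallol ring E, galloyl ester on O3). Flavan numbering is used within each unit.

There are four stereocentres in two isolated pairs. In the upper unit C2 is S and C4 is R, with the two aryl groups trans across ring C. In the lower unit C2 and C3 are both R, cis across ring F. The pairs communicate only through the C4–C8 bond, so neither can be relied on to control the other.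

The free compound carries twelve phenols, among them one catechol and two pyrogallols, and is sensitive to air and base. The gallate is a base-labile ester on a hindered axial hydroxyl. The C4–C8 bond is doubly benzylic to electron-rich rings and can be cleaved by strong acid, and the benzylic ethers O1–C2 can ionise, which would scramble C2.

The hard points are the 4→8 (not 4→6) linkage, the 2,3-cis relation of the lower unit (not the one most ring closures or equilibration give), the 2,4-trans relation of the upper unit, and two phloroglucinol rings of similar reactivity.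

The route rests on one feature. C4 of ring F is an unsubstituted methylene that joins C4a of ring D, a highly nucleophilic aromatic carbon, to the carbinol carbon C3. Cutting C4–C4a turns ring F into a ring D aryl ether of a terminal epoxide whose carbinol carbon carries ring E. Both lower stereocentres then sit in an open chain under reagent control, and the second carbon ortho to the ether oxygen is already occupied by the upper unit, so the linkage is fixed in advance.

## Retrosynthetic reasoning

**17 from 16.** All twelve phenols are carried as benzyl ethers and released in one hydrogenolysis at the end. This keeps every intermediate neutral, chromatographable and insensitive to air, and leaves no protecting-group step after the polyphenol is exposed.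

**16 from 14 and 15, and 14 from 13.** The ester C–O bond at O3 is cut next to last. The galloyl group is base-labile and heavy, so it goes on after all basic alkylations. Before that, the one free phenol of 13 (C7 of ring D) is benzylated to 14, so that only the secondary C3 hydroxyl can be acylated by 15.

**13 from 12 (key disconnection).** The C4–C4a bond of ring F is cut. C4 has no stereochemistry and C4a is activated by three oxygen substituents, so the bond can be formed without creating or endangering a stereocentre. The cut gives 12, the ether of ring D with a terminal epoxide. Its other ortho position carries the flavan-4-yl group, so only the 4→8 isomer can arise. The forward step must activate the epoxide at its methylene carbon with an acid mild enough not to ionise any benzylic C–O bond or the C4–C8 bond.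

**12 from 8 and 11.** The aryl ether bond O–C2 is cut. An invertive etherification turns the erythro epoxy alcohol 11 into the threo ether, which maps onto 2,3-cis after ring closure. The two phenols of 8 that flank the flavanyl group are interchanged by rotation about the C4–aryl bond, so no site selection is needed. The forward reaction has to be a clean bimolecular substitution at a benzylic carbinol carbon.

**11 from 10, and 10 from 9.** The epoxide oxygen and the carbinol configuration of 11 come from a Sharpless kinetic resolution of the racemic allylic alcohol 10, which gives the erythro epoxy alcohol from the fast-reacting enantiomer. 10 is the vinyl adduct of aldehyde 9.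

**8 from 7, and 7 from 5 and 6.** The benzyl group on the phenol para to the flavanyl group is removed in thought. That phenol is the only unflanked one in 7, so it can be addressed by steric control. The bond between C4 of the flavan and the trihydroxyphenyl ring is then cut. The symmetry of 6 removes any regiochemical question, and capture of the C4 cation of the flavan is expected to occur trans to the C2 aryl group.

**5 from 4, 4 from 2 and 3, 2 from 1.** The C4 hydroxyl of 5 is a disposable leaving group obtained by reduction of ketone 4. The C2–aryl bond of 4 is cut to chromone 2 and boronic acid 3. An enantioselective conjugate addition sets C2, the only catalyst-controlled stereocentre of the upper unit. 2 is the dibenzyl ether of 1.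

## Alternatives that were turned down

**Alternative 1: ring A ortho-quinone methide plus styrene.**
- Disconnection: ring C of the upper unit is cut at C3–C4 and O1–C2. This leads to a diaryl carbinol A2, in which one carbon carries the ring A phenol and C8 of the fully benzylated lower unit, and to 3,4-dibenzyloxystyrene A3.
- Forward key step: a chiral phosphoric acid dehydrates A2 to the ring A ortho-quinone methide, A3 adds through its terminal carbon, and the ring A oxygen closes the pyran. The product A1 is the same compound as 16.
- For: it is the most convergent option. Ring C and both upper stereocentres form in one operation, and the product is already the last protected intermediate. On convergence and step count it is stronger than the chosen route.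
- Against: cycloadditions of ortho-quinone methides with styrenes normally place the C2 and C4 aryl groups cis, and the target needs trans. The catalyst would also have to set absolute configuration at a methide carbon that bears a doubly ortho-substituted ring D, in the presence of the lower stereocentres. A2 requires C8-selective functionalisation of a lower unit that has to be made first.
- Comparison: the chosen route sets each stereocentre by a separate, well-understood control element, and the 2,4-trans relation follows the conformational preference of the flavan instead of opposing the intrinsic preference of the cycloaddition.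

**Alternative 2: desymmetrising Mitsunobu closure of a bis-aryl carbinol.**
- Disconnection: O1–C2 of ring C is cut, giving carbinol A5 with two identical 2-hydroxy-4,6-dibenzyloxyphenyl groups on the future C4.
- Forward key step: Mitsunobu activation of the single carbinol lets one of the two diastereotopic phenols displace it with inversion, closing ring C, creating C4 and giving A4.
- For: A5 is symmetric and easy to assemble. A4 already has ring D with one free flanking phenol and both other oxygens benzylated, so it would enter the same etherification and ring closure and save steps 5 and 10. On protecting-group economy it is stronger.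
- Against: the activated carbinol is benzylic to ring B with a para benzyloxy group in conjugation, so the alkoxyphosphonium intermediate can ionise and erode C2. Which aryl group cyclises rests on a 1,3-relation in a six-membered transition state, with no strong element to put the spectator aryl group axial, so 2,4-trans is not assured.
- Comparison: the chosen route sets C2 by conjugate addition, where no leaving group ever sits on that benzylic carbon, and sets C4 by reversible cation capture, which can converge on the trans isomer.

**Alternative 3: retentive fluoride displacement from a syn diol derivative.**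
- Disconnection: O1–C8a of ring F is cut. The precursor A7 is a ring D fluoroarene carrying the upper unit, with a free C2 carbinol and a methoxymethyl ether on C3.
- Forward key step: a crown-ether-activated potassium alkoxide at C2 displaces fluoride from C8a by addition–elimination, with retention at C2, to give A6.
- For: C2 and C3 come from syn dihydroxylation of an E-alkene, and the closure is retentive, so 2,3-cis needs no invertive etherification. No acid is present, and the position of fluorine fixes the regiochemistry. On stereochemical security of the lower unit and on acid sensitivity it is stronger than the chosen route.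
- Against: ring D carries three donor substituents and is about the least suited arene for nucleophilic aromatic substitution. The forcing basic conditions invite elimination and acetal migration. The fluorinated ring must be carried through the attachment of the upper unit and through C–C bond formation at C4a, the two carbinols must be differentiated, and the acetal must be removed at the end.
- Comparison: the chosen route uses ring D in its natural polarity, as a nucleophile, and reaches its precursor in fewer steps from 6.

Key step: step 9

Assumption: the pyridine–oxazoline palladium catalyst is taken to show on chromone 2 the sense of induction it shows on cyclic enones, so the (R)-ligand should give the 2S flavanone; if a first run shows the opposite sense, the (S)-ligand is used and nothing else changes.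

## Route

Step 1
Reactants: 1 5,7-dihydroxy-4H-chromen-4-one
Product: 2 5,7-bis(benzyloxy)-4H-chromen-4-one
Conditions: BnBr, K2CO3, DMF, 70 °C
Reagents that add atoms: benzyl bromide, BrCc1ccccc1
Why: Williamson etherification; the chelated C5 hydroxyl is slower than the C7 hydroxyl but is alkylated on warming with excess halide, and the chromone has no other site that reacts under carbonate.

Step 2
Reactants: 2 5,7-bis(benzyloxy)-4H-chromen-4-one; 3 3,4-bis(benzyloxy)phenylboronic acid
Product: 4 (2S)-5,7-bis(benzyloxy)-2-[3,4-bis(benzyloxy)phenyl]chroman-4-one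
Conditions: Pd(OCOCF3)2 (5 mol %), (R)-t-BuPyOx (6 mol %), NH4PF6 (30 mol %), H2O (5 equiv), ClCH2CH2Cl, 60 °C
Reagents that add atoms: none
Why: Enantioselective palladium-catalysed conjugate addition of an arylboronic acid to a chromone: transmetalation to cationic divalent palladium, insertion of C2=C3 and protonolysis of the palladium enolate by water. The chiral pyridine–oxazoline ligand selects the face of the enone and so sets C2 as S. The near-neutral medium should not open the flavanone to the chalcone, which would racemise C2.

Step 3
Reactants: 4 (2S)-5,7-bis(benzyloxy)-2-[3,4-bis(benzyloxy)phenyl]chroman-4-one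
Product: 5 (2S,4S)-5,7-bis(benzyloxy)-2-[3,4-bis(benzyloxy)phenyl]chroman-4-ol (2,4-cis)
Conditions: NaBH4, THF/MeOH, 0 °C
Reagents that add atoms: none
Why: Borohydride reduction of the aryl ketone; hydride adds axially to the half-chair with the C2 aryl group equatorial and should give mainly the 2,4-cis alcohol. The C4 configuration is of no consequence because this centre is ionised in step 4, so any trans epimer is carried along.

Step 4
Reactants: 5 (2S,4S)-5,7-bis(benzyloxy)-2-[3,4-bis(benzyloxy)phenyl]chroman-4-ol; 6 phloroglucinol
Product: 7 (2S)-2,4-trans-5,7-bis(benzyloxy)-2-[3,4-bis(benzyloxy)phenyl]-4-(2,4,6-trihydroxyphenyl)chroman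
Conditions: 6 (8 equiv), BF3·OEt2 (0.2 equiv), 1,4-dioxane/CH2Cl2 (1:1), 0 °C → rt
Reagents that add atoms: none
Why: Friedel–Crafts alkylation: the Lewis acid ionises the C4 hydroxyl to a cation stabilised by the C5 and C7 oxygens, and excess 6 captures it, which suppresses double alkylation and self-condensation; the symmetry of 6 leaves no regiochemical choice. The nucleophile adds pseudo-axially to the half-chair cation with the C2 aryl group equatorial, hence trans to it; this is also the isomer in which the C4 aryl group avoids the C5 benzyloxy group, so reversible ionisation should converge on it.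

Step 5
Reactants: 7 (2S)-2,4-trans-5,7-bis(benzyloxy)-2-[3,4-bis(benzyloxy)phenyl]-4-(2,4,6-trihydroxyphenyl)chroman
Product: 8 (2S)-2,4-trans-4-[4-(benzyloxy)-2,6-dihydroxyphenyl]-5,7-bis(benzyloxy)-2-[3,4-bis(benzyloxy)phenyl]chroman
Conditions: BnBr (1.0 equiv), K2CO3 (1.1 equiv), DMF, 0 °C → rt
Reagents that add atoms: benzyl bromide, BrCc1ccccc1
Why: Williamson etherification under steric control: with one equivalent of base and halide the hydroxyl para to the flavanyl group reacts, as it is the only phenol not flanked by that bulky substituent. Carbonate in a dipolar aprotic solvent favours O- over C-alkylation.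

Step 6
Reactants: 9 3,4,5-tris(benzyloxy)benzaldehyde
Product: 10 rac-1-[3,4,5-tris(benzyloxy)phenyl]prop-2-en-1-ol
Conditions: CH2=CHMgBr, THF, −78 → 0 °C
Reagents that add atoms: vinylmagnesium bromide, C=C[Mg]Br
Why: Grignard addition to a non-enolisable aryl aldehyde; the racemate is wanted because the next step resolves it.

Step 7
Reactants: 10 rac-1-[3,4,5-tris(benzyloxy)phenyl]prop-2-en-1-ol
Product: 11 (S)-[(2R)-oxiran-2-yl][3,4,5-tris(benzyloxy)phenyl]methanol (erythro)
Conditions: Ti(OiPr)4 (0.2 equiv), L-(+)-diisopropyl tartrate (0.24 equiv), t-BuOOH (0.45 equiv), 4 Å molecular sieves, CH2Cl2, −20 °C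
Reagents that add atoms: tert-butyl hydroperoxide, CC(C)(C)OO
Why: Sharpless kinetic resolution: the catalyst from Ti(OiPr)4 and the L-(+)-tartrate epoxidises the R enantiomer of 10 much faster than the S enantiomer and delivers oxygen to one face of its vinyl group, giving the erythro epoxy alcohol. The carbinol configuration is thus selected and the oxirane carbon is created under reagent control. Less than half an equivalent of oxidant keeps the slow enantiomer out of the product; unreacted (S)-10 is removed by chromatography.

Step 8
Reactants: 8 (2S)-2,4-trans-4-[4-(benzyloxy)-2,6-dihydroxyphenyl]-5,7-bis(benzyloxy)-2-[3,4-bis(benzyloxy)phenyl]chroman; 11 (S)-[(2R)-oxiran-2-yl][3,4,5-tris(benzyloxy)phenyl]methanol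
Product: 12 (2S)-2,4-trans-5,7-bis(benzyloxy)-2-[3,4-bis(benzyloxy)phenyl]-4-{4-(benzyloxy)-2-hydroxy-6-[(R)-[(2R)-oxiran-2-yl][3,4,5-tris(benzyloxy)phenyl]methoxy]phenyl}chroman (threo ether)
Conditions: 11 (1.2 equiv), PPh3, DIAD, THF, 0 °C → rt
Reagents that add atoms: none
Why: Mitsunobu etherification: the phenol protonates the betaine and its phenoxide displaces the alkoxyphosphonium group of 11 by bimolecular substitution with inversion, turning the erythro alcohol into the threo ether that maps onto 2,3-cis; the epoxide is inert to these neutral conditions. The two flanking phenols of 8 are interchanged by rotation about the C4–aryl bond, so either gives 12, and the remaining one is more shielded once the first is etherified.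

Step 9
Reactants: 12 (2S)-2,4-trans-5,7-bis(benzyloxy)-2-[3,4-bis(benzyloxy)phenyl]-4-{4-(benzyloxy)-2-hydroxy-6-[(R)-[(2R)-oxiran-2-yl][3,4,5-tris(benzyloxy)phenyl]methoxy]phenyl}chroman
Product: 13 (2R,3R)-5-(benzyloxy)-2-[3,4,5-tris(benzyloxy)phenyl]chroman-3,7-diol carrying at C8 the (2S)-2,4-trans-5,7-bis(benzyloxy)-2-[3,4-bis(benzyloxy)phenyl]chroman-4-yl group
Conditions: Sc(OTf)3 (10 mol %), (CF3)2CHOH/CH2Cl2 (1:4), 0 °C, 0.005 M
Reagents that add atoms: none
Why: Intramolecular Friedel–Crafts epoxy-arene cyclisation, the known route from aryl glycidyl ethers to chroman-3-ols. Trivalent scandium, helped by the hydrogen-bond network of the fluorinated alcohol, binds the epoxide oxygen; the ring D carbon ortho to the ether oxygen attacks the terminal CH2 carbon opposite the breaking C–O bond, and the arenium ion loses a proton, giving C4–C4a and the C3 hydroxyl. Ring F closes in the 6-endo mode with respect to the epoxide; the 5-exo mode at the internal carbon is disfavoured because that carbon is secondary, crowded by the ring E carbinol carbon and deactivated by the adjacent ether C–O bond, and because the short tether cannot align the arene with its C–O bond. No stereocentre is formed: the C3–O and C2–O bonds are not broken, so the threo ether gives the 2,3-cis chromanol. Regiochemistry is fixed because the other carbon ortho to the ether oxygen bears the flavanyl group, and the attacking carbon is the most electron-rich CH in the molecule (ether oxygen and benzyloxy ortho, free hydroxyl para). High dilution secures chemoselectivity over intermolecular attack by ring A. Ionisation at the ring E benzylic ether is held back because the para oxygen of ring E is twisted out of conjugation by its two benzyloxy neighbours while the meta oxygens withdraw inductively, and a catalytic Lewis acid at 0 °C is below what the upper O1–C2 ether and the C4–C8 bond need to ionise.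

Step 10
Reactants: 13 (2R,3R)-5-(benzyloxy)-2-[3,4,5-tris(benzyloxy)phenyl]chroman-3,7-diol carrying the flavan-4-yl group at C8
Product: 14 (2R,3R)-5,7-bis(benzyloxy)-2-[3,4,5-tris(benzyloxy)phenyl]chroman-3-ol carrying at C8 the (2S)-2,4-trans-5,7-bis(benzyloxy)-2-[3,4-bis(benzyloxy)phenyl]chroman-4-yl group
Conditions: BnBr, K2CO3, DMF, rt → 40 °C
Reagents that add atoms: benzyl bromide, BrCc1ccccc1
Why: Williamson etherification; carbonate deprotonates only the phenol, so the secondary C3 hydroxyl stays free for the esterification, and with ring E fully protected the basic medium offers no pathway for epimerisation at C2.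

Step 11
Reactants: 14 (2R,3R)-5,7-bis(benzyloxy)-2-[3,4,5-tris(benzyloxy)phenyl]chroman-3-ol carrying the flavan-4-yl group at C8; 15 3,4,5-tris(benzyloxy)benzoic acid
Product: 16 dodeca-O-benzyl ether of the target, the 3-O-[3,4,5-tris(benzyloxy)benzoyl] ester of 14
Conditions: 15, DCC, DMAP, CH2Cl2, rt
Reagents that add atoms: none
Why: Steglich esterification; the acylpyridinium species formed from the O-acylisourea is reactive enough for the axial, hindered C3 hydroxyl, and the neutral conditions touch neither benzyl ethers nor stereocentres.

Step 12
Reactants: 16 dodeca-O-benzyl ether of the target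
Product: 17 (2S,4R)-5,7,3',4'-tetrahydroxyflavan-(4→8)-(2R,3R)-epigallocatechin 3-O-gallate (target)
Conditions: H2 (1 atm), Pd(OH)2/C, THF/MeOH, rt, then filtration under argon and lyophilisation
Reagents that add atoms: none
Why: Catalytic hydrogenolysis of the twelve benzyl ethers; the cyclic benzylic ethers O1–C2, the C4–C8 bond and the aryl ester are cleaved much more slowly than O-benzyl groups under these mild conditions, and exclusion of air protects the pyrogallol and catechol rings.

## Compound list

1 | 5,7-dihydroxy-4H-chromen-4-one | O=c1ccoc2cc(O)cc(O)c12 | starting material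
2 | 5,7-bis(benzyloxy)-4H-chromen-4-one | O=c1ccoc2cc(OCc3ccccc3)cc(OCc3ccccc3)c12 | intermediate
3 | 3,4-bis(benzyloxy)phenylboronic acid | OB(O)c1ccc(OCc2ccccc2)c(OCc2ccccc2)c1 | starting material
4 | (2S)-5,7-bis(benzyloxy)-2-[3,4-bis(benzyloxy)phenyl]chroman-4-one | O=C1C[C@@H](c2ccc(OCc3ccccc3)c(OCc3ccccc3)c2)Oc2cc(OCc3ccccc3)cc(OCc3ccccc3)c12 | intermediate
5 | (2S,4S)-5,7-bis(benzyloxy)-2-[3,4-bis(benzyloxy)phenyl]chroman-4-ol | O[C@H]1C[C@@H](c2ccc(OCc3ccccc3)c(OCc3ccccc3)c2)Oc2cc(OCc3ccccc3)cc(OCc3ccccc3)c12 | intermediate
6 | phloroglucinol | Oc1cc(O)cc(O)c1 | starting material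
7 | (2S)-2,4-trans-5,7-bis(benzyloxy)-2-[3,4-bis(benzyloxy)phenyl]-4-(2,4,6-trihydroxyphenyl)chroman | Oc1cc(O)cc(O)c1[C@@H]1C[C@@H](c2ccc(OCc3ccccc3)c(OCc3ccccc3)c2)Oc2cc(OCc3ccccc3)cc(OCc3ccccc3)c21 | intermediate
8 | (2S)-2,4-trans-4-[4-(benzyloxy)-2,6-dihydroxyphenyl]-5,7-bis(benzyloxy)-2-[3,4-bis(benzyloxy)phenyl]chroman | Oc1cc(OCc2ccccc2)cc(O)c1[C@@H]1C[C@@H](c2ccc(OCc3ccccc3)c(OCc3ccccc3)c2)Oc2cc(OCc3ccccc3)cc(OCc3ccccc3)c21 | intermediate
9 | 3,4,5-tris(benzyloxy)benzaldehyde | O=Cc1cc(OCc2ccccc2)c(OCc2ccccc2)c(OCc2ccccc2)c1 | starting material
10 | rac-1-[3,4,5-tris(benzyloxy)phenyl]prop-2-en-1-ol | C=CC(O)c1cc(OCc2ccccc2)c(OCc2ccccc2)c(OCc2ccccc2)c1 | intermediate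
11 | (S)-[(2R)-oxiran-2-yl][3,4,5-tris(benzyloxy)phenyl]methanol | O[C@@H](c1cc(OCc2ccccc2)c(OCc2ccccc2)c(OCc2ccccc2)c1)[C@H]1CO1 | intermediate
12 | threo ether of 8 with 11: (2S)-2,4-trans flavan whose C4 aryl group carries 4-benzyloxy, 2-hydroxy and 6-{(R)-[(2R)-oxiran-2-yl][3,4,5-tris(benzyloxy)phenyl]methoxy} | Oc1cc(OCc2ccccc2)cc(O[C@H](c2cc(OCc3ccccc3)c(OCc3ccccc3)c(OCc3ccccc3)c2)[C@H]2CO2)c1[C@@H]1C[C@@H](c2ccc(OCc3ccccc3)c(OCc3ccccc3)c2)Oc2cc(OCc3ccccc3)cc(OCc3ccccc3)c21 | intermediate
13 | octa-O-benzyl flavan–(4→8)–epigallocatechin with free C3 and C7 hydroxyls on the lower unit, (2R,3R) | O[C@@H]1Cc2c(OCc3ccccc3)cc(O)c([C@@H]3C[C@@H](c4ccc(OCc5ccccc5)c(OCc5ccccc5)c4)Oc4cc(OCc5ccccc5)cc(OCc5ccccc5)c43)c2O[C@@H]1c1cc(OCc2ccccc2)c(OCc2ccccc2)c(OCc2ccccc2)c1 | intermediate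
14 | nona-O-benzyl flavan–(4→8)–epigallocatechin with free C3 hydroxyl | O[C@@H]1Cc2c(OCc3ccccc3)cc(OCc3ccccc3)c([C@@H]3C[C@@H](c4ccc(OCc5ccccc5)c(OCc5ccccc5)c4)Oc4cc(OCc5ccccc5)cc(OCc5ccccc5)c43)c2O[C@@H]1c1cc(OCc2ccccc2)c(OCc2ccccc2)c(OCc2ccccc2)c1 | intermediate
15 | 3,4,5-tris(benzyloxy)benzoic acid | OC(=O)c1cc(OCc2ccccc2)c(OCc2ccccc2)c(OCc2ccccc2)c1 | starting material
16 | dodeca-O-benzyl ether of the target | O=C(O[C@@H]1Cc2c(OCc3ccccc3)cc(OCc3ccccc3)c([C@@H]3C[C@@H](c4ccc(OCc5ccccc5)c(OCc5ccccc5)c4)Oc4cc(OCc5ccccc5)cc(OCc5ccccc5)c43)c2O[C@@H]1c1cc(OCc2ccccc2)c(OCc2ccccc2)c(OCc2ccccc2)c1)c1cc(OCc2ccccc2)c(OCc2ccccc2)c(OCc2ccccc2)c1 | intermediate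
17 | (2S,4R)-5,7,3',4'-tetrahydroxyflavan-(4→8)-(2R,3R)-epigallocatechin 3-O-gallate | O=C(O[C@@H]1Cc2c(O)cc(O)c([C@@H]3C[C@@H](c4ccc(O)c(O)c4)Oc4cc(O)cc(O)c43)c2O[C@@H]1c1cc(O)c(O)c(O)c1)c1cc(O)c(O)c(O)c1 | target

## Step count and least certain steps

Total: 12 steps. Longest linear sequence: 10 steps (steps 1, 2, 3, 4, 5, 8, 9, 10, 11, 12); the epoxy alcohol branch (steps 6 and 7) joins at step 8.

**Step 9 (key step).**
- Risk: acid-induced ionisation of a benzylic C–O bond (the upper O1–C2 ether with its para benzyloxy group, or the ring E carbinol ether), which would scramble C2 or fragment the molecule. Opening of the epoxide by ring A of a second molecule, hydride shift to the aldehyde, or 5-exo closure are further losses. The cause is that 12 holds several acid-sensitive groups and two nucleophilic rings besides ring D.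
- Fallback: the order of ring closure and interflavan bond formation is reversed; it sets out from 11 and 5 and comes back at 14. 11 is coupled under the conditions of step 8 with commercial 3,5-bis(benzyloxy)phenol (Oc1cc(OCc2ccccc2)cc(OCc2ccccc2)c1), an unhindered phenol, to give 1,3-bis(benzyloxy)-5-{(R)-[(2R)-oxiran-2-yl][3,4,5-tris(benzyloxy)phenyl]methoxy}benzene F1. F1 has one nucleophilic ring with two equivalent ortho positions and belongs to the very substrate class for which the cyclisation is established; the same acid closes it to 5,7,3',4',5'-penta-O-benzyl-(−)-epigallocatechin F2. The cation from 5 (TMSOTf, CH2Cl2, −78 → −40 °C) is then captured by an excess of F2 at C8, trans to the C2 aryl group, giving 14. The price is that 4→8 against 4→6 selectivity must be earned in that coupling.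

**Step 8.**
- Risk: slow capture of the alkoxyphosphonium intermediate by a phenol flanked by the flavanyl group, so that alkylation of the hydrazide or elimination takes over, and partial ionisation of the benzylic intermediate with loss of clean inversion.
- Fallback: no ether is formed at a carbinol at all; it sets out from 5 and comes back at 16. Commercial (−)-epigallocatechin gallate is benzylated on its eight phenols (BnBr, K2CO3, DMF) to octa-O-benzyl-(−)-epigallocatechin gallate F3, and the cation from 5 (TMSOTf, CH2Cl2, −78 °C) is captured by the ring D of F3 at C8 to give 16 directly. The reordered sequence described for step 9 would relieve the hindrance but still depends on an inversion at the same carbinol, which is why this fallback is kept separate.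

**Step 5.**
- Risk: over-alkylation and alkylation at a flanking hydroxyl, because the three phenols differ only in shielding, together with some C-benzylation of the electron-rich ring.
- Fallback: the para oxygen is marked by a group that can only reach the unflanked phenol; it sets out from 7 and comes back at 14. 7 is silylated (iPr3SiCl, imidazole, DMF) to the para triisopropylsilyl ether F4. F4 is etherified with 11 as in step 8 to the epoxy ether F5, and F5 is cyclised as in step 9 to the chromanol F6, which has a silyl ether at C5 and free hydroxyls at C3 and C7. Treatment of F6 with Bu4NF and then BnBr and K2CO3 in DMF benzylates both ring D phenols and gives 14.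

**Step 2.**
- Risk: slow insertion of the electron-rich, 5-alkoxy-substituted chromone, with protodeboronation of the electron-rich boronic acid competing, or insufficient facial selectivity.
- Fallback: the configuration at C2 is secured at the reduction stage instead; it sets out from 2 and 3 and comes back at 5. The conjugate addition is run with an achiral ligand (Pd(OCOCF3)2, 2,2'-bipyridine) to give the racemic flavanone F7. F7 is then subjected to a kinetic resolution by asymmetric transfer hydrogenation (RuCl[(S,S)-TsDPEN](p-cymene), HCO2H/Et3N, EtOAc, rt; the catalyst enantiomer that reduces the 2S ketone). The 2S ketone is reduced to 5 and the 2R ketone is left behind, so steps 2 and 3 merge.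

**Step 7.**
- Risk: the epoxy alcohol is the product, not the recovered substrate, of a kinetic resolution, so its enantiomeric purity is bounded by the rate ratio and cannot be raised by pushing conversion. The slow epoxidation of a monosubstituted alkene also gives titanium-mediated opening of the product time to compete.
- Fallback: the enantiomer is purified as recovered substrate first; it sets out from 10 and comes back at 11. 10 is resolved with the catalyst from Ti(OiPr)4 and D-(−)-diisopropyl tartrate, run past half conversion, so that (R)-1-[3,4,5-tris(benzyloxy)phenyl]prop-2-en-1-ol F8 is recovered; its purity rises with conversion. F8 is then epoxidised to completion with the L-(+)-tartrate catalyst, the matched combination, giving 11.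

## Further compounds

F1 | step 9 | 1,3-bis(benzyloxy)-5-{(R)-[(2R)-oxiran-2-yl][3,4,5-tris(benzyloxy)phenyl]methoxy}benzene | C(c1ccccc1)Oc1cc(OCc2ccccc2)cc(O[C@H](c2cc(OCc3ccccc3)c(OCc3ccccc3)c(OCc3ccccc3)c2)[C@H]2CO2)c1
F2 | step 9 | 5,7,3',4',5'-penta-O-benzyl-(−)-epigallocatechin | O[C@@H]1Cc2c(OCc3ccccc3)cc(OCc3ccccc3)cc2O[C@@H]1c1cc(OCc2ccccc2)c(OCc2ccccc2)c(OCc2ccccc2)c1
F3 | step 8 | octa-O-benzyl-(−)-epigallocatechin gallate | O=C(O[C@@H]1Cc2c(OCc3ccccc3)cc(OCc3ccccc3)cc2O[C@@H]1c1cc(OCc2ccccc2)c(OCc2ccccc2)c(OCc2ccccc2)c1)c1cc(OCc2ccccc2)c(OCc2ccccc2)c(OCc2ccccc2)c1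
F4 | step 5 | (2S)-2,4-trans-5,7-bis(benzyloxy)-2-[3,4-bis(benzyloxy)phenyl]-4-[2,6-dihydroxy-4-(triisopropylsilyloxy)phenyl]chroman | CC(C)[Si](Oc1cc(O)c([C@@H]2C[C@@H](c3ccc(OCc4ccccc4)c(OCc4ccccc4)c3)Oc3cc(OCc4ccccc4)cc(OCc4ccccc4)c32)c(O)c1)(C(C)C)C(C)C
F5 | step 5 | analogue of 12 with a triisopropylsilyl ether in place of the ring D benzyl ether | Oc1cc(O[Si](C(C)C)(C(C)C)C(C)C)cc(O[C@H](c2cc(OCc3ccccc3)c(OCc3ccccc3)c(OCc3ccccc3)c2)[C@H]2CO2)c1[C@@H]1C[C@@H](c2ccc(OCc3ccccc3)c(OCc3ccccc3)c2)Oc2cc(OCc3ccccc3)cc(OCc3ccccc3)c21
F6 | step 5 | analogue of 13 with a triisopropylsilyl ether at C5 of ring D | O[C@@H]1Cc2c(O[Si](C(C)C)(C(C)C)C(C)C)cc(O)c([C@@H]3C[C@@H](c4ccc(OCc5ccccc5)c(OCc5ccccc5)c4)Oc4cc(OCc5ccccc5)cc(OCc5ccccc5)c43)c2O[C@@H]1c1cc(OCc2ccccc2)c(OCc2ccccc2)c(OCc2ccccc2)c1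
F7 | step 2 | rac-5,7-bis(benzyloxy)-2-[3,4-bis(benzyloxy)phenyl]chroman-4-one | O=C1CC(c2ccc(OCc3ccccc3)c(OCc3ccccc3)c2)Oc2cc(OCc3ccccc3)cc(OCc3ccccc3)c12
F8 | step 7 | (R)-1-[3,4,5-tris(benzyloxy)phenyl]prop-2-en-1-ol | C=C[C@@H](O)c1cc(OCc2ccccc2)c(OCc2ccccc2)c(OCc2ccccc2)c1
A1 | alternative 1 | dodeca-O-benzyl ether of the target (identical with 16) | O=C(O[C@@H]1Cc2c(OCc3ccccc3)cc(OCc3ccccc3)c([C@@H]3C[C@@H](c4ccc(OCc5ccccc5)c(OCc5ccccc5)c4)Oc4cc(OCc5ccccc5)cc(OCc5ccccc5)c43)c2O[C@@H]1c1cc(OCc2ccccc2)c(OCc2ccccc2)c(OCc2ccccc2)c1)c1cc(OCc2ccccc2)c(OCc2ccccc2)c(OCc2ccccc2)c1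
A2 | alternative 1 | octa-O-benzyl-epigallocatechin gallate carrying at C8 a [2-hydroxy-4,6-bis(benzyloxy)phenyl](hydroxy)methyl group, either carbinol epimer | O=C(O[C@@H]1Cc2c(OCc3ccccc3)cc(OCc3ccccc3)c(C(O)c3c(O)cc(OCc4ccccc4)cc3OCc3ccccc3)c2O[C@@H]1c1cc(OCc2ccccc2)c(OCc2ccccc2)c(OCc2ccccc2)c1)c1cc(OCc2ccccc2)c(OCc2ccccc2)c(OCc2ccccc2)c1
A3 | alternative 1 | 3,4-bis(benzyloxy)styrene | C=Cc1ccc(OCc2ccccc2)c(OCc2ccccc2)c1
A4 | alternative 2 | (2S)-2,4-trans-5,7-bis(benzyloxy)-2-[3,4-bis(benzyloxy)phenyl]-4-[2-hydroxy-4,6-bis(benzyloxy)phenyl]chroman | Oc1cc(OCc2ccccc2)cc(OCc2ccccc2)c1[C@@H]1C[C@@H](c2ccc(OCc3ccccc3)c(OCc3ccccc3)c2)Oc2cc(OCc3ccccc3)cc(OCc3ccccc3)c21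
A5 | alternative 2 | (1R)-1-[3,4-bis(benzyloxy)phenyl]-3,3-bis[2-hydroxy-4,6-bis(benzyloxy)phenyl]propan-1-ol | O[C@H](CC(c1c(O)cc(OCc2ccccc2)cc1OCc1ccccc1)c1c(O)cc(OCc2ccccc2)cc1OCc1ccccc1)c1ccc(OCc2ccccc2)c(OCc2ccccc2)c1
A6 | alternative 3 | nona-O-benzyl flavan–(4→8)–epigallocatechin 3-O-methoxymethyl ether | COCO[C@@H]1Cc2c(OCc3ccccc3)cc(OCc3ccccc3)c([C@@H]3C[C@@H](c4ccc(OCc5ccccc5)c(OCc5ccccc5)c4)Oc4cc(OCc5ccccc5)cc(OCc5ccccc5)c43)c2O[C@@H]1c1cc(OCc2ccccc2)c(OCc2ccccc2)c(OCc2ccccc2)c1
A7 | alternative 3 | ring D fluoroarene carrying the upper flavan, with the open chain CH2–CH(OCH2OCH3)–CH(OH)–(ring E), syn | COCO[C@H](Cc1c(OCc2ccccc2)cc(OCc2ccccc2)c([C@@H]2C[C@@H](c3ccc(OCc4ccccc4)c(OCc4ccccc4)c3)Oc3cc(OCc4ccccc4)cc(OCc4ccccc4)c32)c1F)[C@H](O)c1cc(OCc2ccccc2)c(OCc2ccccc2)c(OCc2ccccc2)c1
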